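The data stem from a simulated flask from invented constants, noise included.

4 questions stand here on two flasks, and most of them come down to how much starting material survives 2.0 min.

common to all: starting material 0.20 M

| charge | reagent | second substrate | third substrate | remark | time |
|---|---|---|---|---|---|
| epsilon | 0.27 M | 0.20 M | 0.20 M | run made earlier |  |
| gamma | 0.44 M | 0.20 M | 0.20 M | run made earlier |  |
| theta | 0.63 M | 0.20 M | 0.20 M | run made earlier |  |
| blue | 0.300 M | 0.200 M | 0.200 M |  | 2.0 min |
| green | 0.750 M | 0.200 M | 0.200 M |  | 2.0 min |

| run | time / s | target / % | starting material / % | over-reaction product / % |
|---|---|---|---|---|
| epsilon | 10.0 | 5 | 94 | 0 |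
| epsilon | 20.0 | 8 | 88 | 1 |
| epsilon | 50.0 | 18 | 81 | 2 |
| epsilon | 120 | 33 | 67 | 2 |
| gamma | 30.0 | 21 | 78 | 0 |
| gamma | 60.0 | 36 | 66 | 2 |
| gamma | 90.0 | 38 | 54 | 4 |
| gamma | 120 | 45 | 48 | 5 |
| theta | 15.0 | 14 | 82 | 0 |
| theta | 40.0 | 36 | 65 | 0 |
| theta | 80.0 | 51 | 44 | 7 |
| theta | 120 | 57 | 34 | 9 |

(each reading ± 1.5 percentage points)

- which of these there is most of at the end, counted by the starting material in it, blue (starting material / target / over-reaction product)
- which of these there is most of at the end, counted by the starting material in it, green (starting material / target / over-reaction product)
- final amount of the leader among these, as a percentage of the starting material charged, in blue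
- final amount of the leader among these, as a percentage of the starting material charged, in green

- what was read earlier has a scatter of 1.5 percentage points, one standard deviation

Take the loss of starting material as k times starting material times reagent. Divide by the starting material and integrate, and you get ln(charged/left) = k × (area under the reagent curve). Call the left side the exposure; you need only the ratio of what is left to what was charged. If the reagent held still, the pseudo-first-order case, exposure per molar of reagent charged would match from run to run at equal time.

At 120 s, which is the asked time, that figure reads 1.48 /M in epsilon, 1.67 /M in gamma and 1.71 /M in theta. This ratio, exposure over reagent charge, is the quantity to carry. Epsilon's figure is less than theta's, so, as far as these scattered readings show, the reagent does not hold still.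

My reckoning for blue interpolates to 1.52 /M, which leaves 63.5% starting material. That is more than the 36.5% gone, so starting material leads in blue. For green I carry theta's figure, which gives an exposure of 1.28 and leaves 27.7%. With theta's 9% of over-reaction product, target in green comes to 63.3%.

The forecast says starting material at 63% in blue and target at 61% in green, holding that “the rate is roughly first order in reagent”. We part on green's over-reaction product, where it takes about 12.

Blue gives starting material at 62.8%, and green gives target at 63.2%, so the forecast stands; blue's starting material moves 6 points at 0.359 M of reagent.

    starting material + reagent → target (k = 0.0227 /M/s)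
    second substrate + reagent → second product (k = 0.0159 /M/s)
    third substrate + reagent → third product (k = 0.0278 /M/s)
    target → over-reaction product (k = 0.00179 /s)
    2 third substrate → homo dimer (k = 0.0164 /M/s)

Neither flask has come to rest. Ten times the time at the carried pace gives green an exposure of 12.8. It reaches 6.52 at 20.0 min, with 0.148% starting material and 24.7% of its reagent charge left. Blue, at that time, is reckoned at 4.55 and reaches 0.860, holding 42.3% starting material with 0.206% of its reagent charge. Target by then has sunk to 9.08% in blue and 14.7% in green, and over-reaction product stands at 48.6% in blue and 85.1% in green.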